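**Strategy.** The 2,5-dihydro-1-benzoxepine is opened at O1–C2 and then at the two bonds that flank its only ring alkene, C3–C1' and C4–C5. The O1–C2–C3=C4 unit of the oxepine ring is propargyl alcohol. In one flask a homofarnesyl Grignard reagent adds anti across its magnesium alkoxide (CuI), and the (Z)-alkenylmagnesium so formed captures, at the future benzylic carbon C5, an o-quinone methide released from the benzoate ring. The precursors are homofarnesylmagnesium bromide, propargyl alcohol and methyl 4-(Boc-oxy)-3-(hydroxymethyl)benzoate. The coupled diol contains all carbons of the target with its two hydroxyl groups cis across the new alkene, so Mitsunobu etherification and ester hydrolysis finish the synthesis.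

Key step: step 8

Remark: the target has no stereocentre; its two E alkenes are carried unchanged from commercial (2E,6E)-farnesol, assumed to be a single geometric isomer, and the ring alkene (CH2O and CH2Ar cis) is set in the key step.

Step 1
Reactants: 1 (2E,6E)-farnesol
Product: 2 (2E,6E)-farnesal
Conditions: PhI(OAc)2 (1.1 equiv), TEMPO (10 mol %), CH2Cl2, 0 → 20 °C
Reagents that add atoms: none
Why: The TEMPO/PhI(OAc)2 oxidation (oxoammonium-mediated) should convert the primary allylic alcohol into the enal under near-neutral conditions, without over-oxidation, without attack on the trisubstituted alkenes and without erosion of the 2E geometry.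

Step 2
Reactants: 2 (2E,6E)-farnesal
Product: 3 (3E,7E)-4,8,12-trimethyltrideca-1,3,7,11-tetraene
Conditions: Ph3PCH3Br (1.3 equiv), KOt-Bu (1.2 equiv), THF, 0 °C; then 2, −78 → 0 °C
Reagents that add atoms: methyltriphenylphosphonium bromide, C[P+](c1ccccc1)(c1ccccc1)c1ccccc1.[Br-]
Why: Wittig methylenation with the non-stabilised ylide, kept free of excess base so that the enal is neither deconjugated nor isomerised, should turn the aldehyde into the terminal vinyl group.

Step 3
Reactants: 3 (3E,7E)-4,8,12-trimethyltrideca-1,3,7,11-tetraene
Product: 4 (3E,7E)-4,8,12-trimethyltrideca-3,7,11-trien-1-ol (homofarnesol)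
Conditions: 9-BBN (1.1 equiv), THF, 0 → 20 °C; then 3 M NaOH, 30% H2O2, 0 → 20 °C
Reagents that add atoms: hydrogen peroxide, OO
Why: Hydroboration–oxidation with the bulky 9-BBN should take place only at the monosubstituted terminal alkene of the diene, with boron at C1 (anti-Markovnikov), and leave the three trisubstituted alkenes alone, as in the classical one-carbon homologation of terpenols.

Step 4
Reactants: 4 (3E,7E)-4,8,12-trimethyltrideca-3,7,11-trien-1-ol
Product: 5 (6E,10E)-13-bromo-2,6,10-trimethyltrideca-2,6,10-triene (homofarnesyl bromide)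
Conditions: CBr4 (1.2 equiv), PPh3 (1.25 equiv), CH2Cl2, 0 °C
Reagents that add atoms: carbon tetrabromide, BrC(Br)(Br)Br
Why: Appel bromination replaces the primary hydroxyl by SN2 displacement of the oxyphosphonium under neutral conditions, which the acid-sensitive polyene should tolerate.

Step 5
Reactants: 5 (6E,10E)-13-bromo-2,6,10-trimethyltrideca-2,6,10-triene
Product: 6 [(3E,7E)-4,8,12-trimethyltrideca-3,7,11-trien-1-yl]magnesium bromide (titrated THF solution, used directly)
Conditions: Mg turnings (I2-activated), THF, 20 → 40 °C
Reagents that add atoms: magnesium, [Mg]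
Why: Oxidative insertion of magnesium into the primary C–Br bond gives the homoallylic Grignard reagent, whose alkene geometry is secure because closure to a cyclopropylcarbinyl species would require a tertiary carbanion.

Step 6
Reactants: 7 methyl 3-formyl-4-hydroxybenzoate
Product: 8 methyl 4-[(tert-butoxycarbonyl)oxy]-3-formylbenzoate
Conditions: Boc2O (1.1 equiv), DMAP (5 mol %), i-Pr2NEt (0.2 equiv), CH2Cl2, 0 → 20 °C
Reagents that add atoms: di-tert-butyl dicarbonate, CC(C)(C)OC(=O)OC(=O)OC(C)(C)C
Why: DMAP-catalysed O-acylation of the acidic phenol with Boc2O should give the aryl tert-butyl carbonate and leave the aldehyde and the methyl ester untouched.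

Step 7
Reactants: 8 methyl 4-[(tert-butoxycarbonyl)oxy]-3-formylbenzoate
Product: 9 methyl 4-[(tert-butoxycarbonyl)oxy]-3-(hydroxymethyl)benzoate
Conditions: BH3·THF (0.7 equiv), THF, −10 → 0 °C; then pH 7 buffer, 0 °C; product kept cold and used promptly
Reagents that add atoms: none
Why: Chemoselective borane reduction of the aldehyde runs through neutral alkoxyboranes and never through a free alkoxide, so the Boc group should stay on the phenolic oxygen and the ester and carbonate should survive at 0 °C, whereas a borohydride, whose basic alkoxide intermediates trigger Boc migration and loss of carbonate, is avoided for that reason.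

Step 8
Reactants: 6 [(3E,7E)-4,8,12-trimethyltrideca-3,7,11-trien-1-yl]magnesium bromide; 10 prop-2-yn-1-ol; 9 methyl 4-[(tert-butoxycarbonyl)oxy]-3-(hydroxymethyl)benzoate
Product: 13 methyl 4-hydroxy-3-[(2Z,6E,10E)-3-(hydroxymethyl)-7,11,15-trimethylhexadeca-2,6,10,14-tetraen-1-yl]benzoate, via alkenylmagnesium chelate 11 (not isolated), via o-quinone methide 12 (not isolated)
Conditions: 10 (1.7 equiv), t-BuMgCl (1.7 equiv), Et2O–THF, −40 → 0 °C; CuI (15 mol %), then 6 (1.5 equiv), −20 → 20 °C; cooled to −78 °C; magnesium alkoxide of 9 [9 (1.0 equiv), t-BuMgCl (1.0 equiv), THF, −78 °C] added by cannula, −78 → 20 °C; aq. NH4Cl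
Reagents that add atoms: none
Why: Proposed new method: catalytic CuI converts 6 into an alkylcopper species that adds across the alkyne of the chloromagnesium alkoxide of 10 with the alkyl group at the internal carbon (C3–C1') and, through O–Mg chelation, the metal at the terminal carbon anti to the new chain, so that transmetalation leaves the five-membered chelate 11 with magnesium cis to CH2O. On warming, the magnesium alkoxide of 9 passes its Boc group from the phenolic to the benzylic oxygen, the phenoxide expels tert-butyl carbonate, and the exocyclic methylene of the resulting 12 is attacked by the alkenyl–magnesium bond of 11 in a rearomatising 1,4-addition that forms C4–C5 with retention of the alkene geometry. The closest known reaction types are the copper-catalysed anti-carbomagnesiation of propargyl alcohol with electrophilic trapping of the alkenylmagnesium (I2, allyl halides, CO2) and the addition of Grignard reagents to o-quinone methides liberated from O-Boc salicyl alcohols; only their union in one flask is without precedent. No ring is closed and no stereocentre is formed; the Z geometry at C3=C4, on which the later ring closure depends, is fixed by the chelate. The step needs attack at the methylene and not at the ester or carbonate carbonyl groups, which is secured by the low temperature, by the high electrophilicity of 12 (raised further by the ester para to its carbonyl oxygen) and by the fact that after Boc migration the ester is conjugated to a phenoxide and thus deactivated. Using t-BuMgCl for both O–H deprotonations keeps 6 and 11 from being spent as bases, and any copper-mediated direct displacement of the benzylic carbonate would form the same bond.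

Step 9
Reactants: 13 methyl 4-hydroxy-3-[(2Z,6E,10E)-3-(hydroxymethyl)-7,11,15-trimethylhexadeca-2,6,10,14-tetraen-1-yl]benzoate
Product: 14 methyl 3-[(3E,7E)-4,8,12-trimethyltrideca-3,7,11-trien-1-yl]-2,5-dihydro-1-benzoxepine-7-carboxylate
Conditions: PPh3 (1.5 equiv), DIAD (1.5 equiv), THF (0.01 M), 0 → 20 °C
Reagents that add atoms: none
Why: In this intramolecular Mitsunobu etherification the acidic phenol (para ester) protonates the betaine and its phenoxide displaces the primary allylic oxyphosphonium by 7-exo-tet SN2 attack, the Z alkene holding both termini within reach, so that O1–C2 and the oxepine ring should form.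

Step 10
Reactants: 14 methyl 3-[(3E,7E)-4,8,12-trimethyltrideca-3,7,11-trien-1-yl]-2,5-dihydro-1-benzoxepine-7-carboxylate
Product: 15 3-[(3E,7E)-4,8,12-trimethyltrideca-3,7,11-trien-1-yl]-2,5-dihydro-1-benzoxepine-7-carboxylic acid (callophycoic acid F)
Conditions: LiOH·H2O (5 equiv), THF–MeOH–H2O, 40 °C; then 1 M HCl to pH 3, 0 °C
Reagents that add atoms: lithium hydroxide, [Li+].[OH-]
Why: Saponification (BAc2 ester hydrolysis) with LiOH should cleave the methyl ester, and brief cold acidification should liberate the acid without moving the ring alkene or protonating the trisubstituted alkenes.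

**Compound list**

1 | (2E,6E)-farnesol | CC(C)=CCC/C(C)=C/CC/C(C)=C/CO | starting material
2 | (2E,6E)-farnesal | CC(C)=CCC/C(C)=C/CC/C(C)=C/C=O | intermediate
3 | (3E,7E)-4,8,12-trimethyltrideca-1,3,7,11-tetraene | CC(C)=CCC/C(C)=C/CC/C(C)=C/C=C | intermediate
4 | (3E,7E)-4,8,12-trimethyltrideca-3,7,11-trien-1-ol | CC(C)=CCC/C(C)=C/CC/C(C)=C/CCO | intermediate
5 | (6E,10E)-13-bromo-2,6,10-trimethyltrideca-2,6,10-triene | CC(C)=CCC/C(C)=C/CC/C(C)=C/CCBr | intermediate
6 | [(3E,7E)-4,8,12-trimethyltrideca-3,7,11-trien-1-yl]magnesium bromide | CC(C)=CCC/C(C)=C/CC/C(C)=C/CC[Mg]Br | intermediate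
7 | methyl 3-formyl-4-hydroxybenzoate | COC(=O)c1ccc(O)c(C=O)c1 | starting material
8 | methyl 4-[(tert-butoxycarbonyl)oxy]-3-formylbenzoate | COC(=O)c1ccc(OC(=O)OC(C)(C)C)c(C=O)c1 | intermediate
9 | methyl 4-[(tert-butoxycarbonyl)oxy]-3-(hydroxymethyl)benzoate | COC(=O)c1ccc(OC(=O)OC(C)(C)C)c(CO)c1 | intermediate
10 | prop-2-yn-1-ol | C#CCO | starting material
11 | 4-[(3E,7E)-4,8,12-trimethyltrideca-3,7,11-trien-1-yl]-2,5-dihydro-1,2-oxamagnesole (cyclic alkenylmagnesium alkoxide, Mg cis to CH2O) | CC(C)=CCC/C(C)=C/CC/C(C)=C/CCC1=C[Mg]OC1 | intermediate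
12 | methyl 3-methylidene-4-oxocyclohexa-1,5-diene-1-carboxylate (o-quinone methide) | COC(=O)C1=CC(=C)C(=O)C=C1 | intermediate
13 | methyl 4-hydroxy-3-[(2Z,6E,10E)-3-(hydroxymethyl)-7,11,15-trimethylhexadeca-2,6,10,14-tetraen-1-yl]benzoate | CC(C)=CCC/C(C)=C/CC/C(C)=C/CC/C(CO)=C/Cc1cc(C(=O)OC)ccc1O | intermediate
14 | methyl 3-[(3E,7E)-4,8,12-trimethyltrideca-3,7,11-trien-1-yl]-2,5-dihydro-1-benzoxepine-7-carboxylate | CC(C)=CCC/C(C)=C/CC/C(C)=C/CCC1=CCc2cc(C(=O)OC)ccc2OC1 | intermediate
15 | callophycoic acid F, 3-[(3E,7E)-4,8,12-trimethyltrideca-3,7,11-trien-1-yl]-2,5-dihydro-1-benzoxepine-7-carboxylic acid | CC(C)=CCC/C(C)=C/CC/C(C)=C/CCC1=CCc2cc(C(=O)O)ccc2OC1 | target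

**Step count and risks**

Total step count: 10. Longest linear sequence: 8 steps (steps 1–5, 8, 9, 10); the arene branch (steps 6, 7) joins at step 8.

Steps most likely to fail:

1. Step 8. The alkenylmagnesium chelate may be consumed by proton transfer or by slow, incomplete carbomagnesiation, and the o-quinone methide may oligomerise or be intercepted by residual alkyl Grignard before the alkenyl nucleophile reaches it. The fallback uses known chemistry only, sets out from 6, 10 and 9 and returns at 13. The CuI-catalysed carbomagnesiation of the t-BuMgCl-derived alkoxide of 10 with 6 is run as above but quenched with I2 at −78 °C, a documented trapping, to give (2Z)-3-iodo-2-[(3E,7E)-4,8,12-trimethyltrideca-3,7,11-trien-1-yl]prop-2-en-1-ol F1. Separately, 9 is brominated (CBr4, PPh3, CH2Cl2, 0 °C) to methyl 3-(bromomethyl)-4-[(tert-butoxycarbonyl)oxy]benzoate F2. Zinc insertion (Zn dust, LiCl, THF, 20 °C) then gives bromo{[2-[(tert-butoxycarbonyl)oxy]-5-(methoxycarbonyl)phenyl]methyl}zinc F3. Negishi coupling of F1 with an excess of F3 (Pd(OAc)2, SPhos, THF, 20 °C) proceeds with retention of the alkene geometry and tolerates the free hydroxyl. It should give methyl 4-[(tert-butoxycarbonyl)oxy]-3-[(2Z,6E,10E)-3-(hydroxymethyl)-7,11,15-trimethylhexadeca-2,6,10,14-tetraen-1-yl]benzoate F4. Methanolysis of the aryl carbonate (K2CO3 cat., MeOH, 0 °C) then gives 13.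

2. Step 9. Closure of the seven-membered ring may lose to intermolecular etherification, to SN2' attack of the phenoxide at C4 (five-membered ring closure) or to elimination of the oxyphosphonium to a conjugated diene. The fallback sets out from 13 and returns at 14, with activation and ring closure separated. Corey–Kim chlorination (NCS, Me2S, CH2Cl2, −20 → 0 °C) should convert only the allylic alcohol, without allylic transposition, into methyl 3-[(2Z,6E,10E)-3-(chloromethyl)-7,11,15-trimethylhexadeca-2,6,10,14-tetraen-1-yl]-4-hydroxybenzoate F5. Slow addition of F5 to Cs2CO3 in DMF at 20 °C (high dilution) then closes O1–C2 by intramolecular Williamson etherification to give 14.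

3. Step 7. The Boc group may migrate to the new benzylic oxygen during reduction or work-up, followed by loss of carbonate, and the ester may be partly reduced. The fallback sets out from 7 and returns at 9, with the order of reduction and protection reversed so that no hydride reagent meets the aryl carbonate. NaBH4 in MeOH at 0 °C reduces 7 to methyl 4-hydroxy-3-(hydroxymethyl)benzoate F6. Boc2O (1.0 equiv) with catalytic DMAP in CH2Cl2 at 0 °C, stopped with aqueous citric acid as soon as the phenol is consumed, should then acylate only the far more acidic phenolic hydroxyl to give 9.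

**Further compounds**

F1 | step 8 | (2Z)-3-iodo-2-[(3E,7E)-4,8,12-trimethyltrideca-3,7,11-trien-1-yl]prop-2-en-1-ol | CC(C)=CCC/C(C)=C/CC/C(C)=C/CC/C(CO)=C/I
F2 | step 8 | methyl 3-(bromomethyl)-4-[(tert-butoxycarbonyl)oxy]benzoate | COC(=O)c1ccc(OC(=O)OC(C)(C)C)c(CBr)c1
F3 | step 8 | bromo{[2-[(tert-butoxycarbonyl)oxy]-5-(methoxycarbonyl)phenyl]methyl}zinc | COC(=O)c1ccc(OC(=O)OC(C)(C)C)c(C[Zn]Br)c1
F4 | step 8 | methyl 4-[(tert-butoxycarbonyl)oxy]-3-[(2Z,6E,10E)-3-(hydroxymethyl)-7,11,15-trimethylhexadeca-2,6,10,14-tetraen-1-yl]benzoate | CC(C)=CCC/C(C)=C/CC/C(C)=C/CC/C(CO)=C/Cc1cc(C(=O)OC)ccc1OC(=O)OC(C)(C)C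
F5 | step 9 | methyl 3-[(2Z,6E,10E)-3-(chloromethyl)-7,11,15-trimethylhexadeca-2,6,10,14-tetraen-1-yl]-4-hydroxybenzoate | CC(C)=CCC/C(C)=C/CC/C(C)=C/CC/C(CCl)=C/Cc1cc(C(=O)OC)ccc1O
F6 | step 7 | methyl 4-hydroxy-3-(hydroxymethyl)benzoate | COC(=O)c1ccc(O)c(CO)c1
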